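The constants used here were set for the occasion; the flask was simulated.

A neighbour flask, run for the same time but charged with 25 mM of solid substrate where this flask has 41 mM, looks nearly the same, so I reckoned the two side by side.

solid substrate 41 mM; gas 2.5 mM (held); time 5.0 min

    gas ⇌ partner, rate k1*(csat - [partner]) (k1 = 0.0199 s⁻¹, csat = 2.5 mM)
    partner → decomposed reagent (k2 = 0.00345 s⁻¹)
    2 solid substrate → homo dimer (k3 = 0.718 L mol⁻¹ s⁻¹)
    solid product ⇌ target, rate k4*(cs4 - [target]) while solid is left; crystals form when [target] > cs4 (cs4 = 19 mM, k4 = 0.353 s⁻¹)
    dissolved substrate + partner → target (k5 = 52.2 L mol⁻¹ s⁻¹)
    solid substrate ⇌ dissolved substrate, rate k6*(cs6 - [dissolved substrate]) while solid is left; crystals form when [dissolved substrate] > cs6 (cs6 = 33 mM, k6 = 0.0828 s⁻¹)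

1. the target and solid product together standing at 5.0 min, as a percentage of the solid substrate charged
2. concentration of dissolved substrate in solution at 5.0 min, in percent of saturation

- a species is counted by the solid substrate in it: one homo dimer counts as two
- amounts and yields of target count solid product too
- two of one species on the left: rate k times its square, two consumed each time
- given per volume of solution although it is solid: solid substrate, solid product
- at the start none of partner is dissolved
- at the start none of the solid substrate is in solution
- dissolved substrate means what is dissolved; the solid is not counted in it
- run time (flask): 5.0 min

**Gas budget.** With the dissolved substrate of this flask at half of saturation, partner is taken up with a pseudo-first-order constant of 0.861 s⁻¹, which is much larger than the decomposition constant, 0.00345 s⁻¹, and the transfer coefficient, 0.0199 s⁻¹. I therefore expected partner in this flask to stay near 0.0578 mM, far below its saturation, and took the gas transfer as the rate-limiting step. The target made is then the gas budget, the transfer coefficient times the saturation concentration times the time, 14.9 mM. The charge does not enter it, so I gave both flasks the same amount, and it stays below the solubility of target, 19 mM, so I expected no crystals. As a share of the charge it is 36.4% in this flask and 59.7% in the neighbour.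

**Fraction left.** I reckoned what stays dissolved as the charge minus the homo dimer share minus the budget. At the start, this flask's solid goes to homo dimer at 2.41 mM s⁻¹ and the neighbour's at 0.898 mM s⁻¹, while each dissolves at 2.73 mM s⁻¹. A solid falling in a straight line averages a third of its starting square, so I took that part of each dimer rate and held dissolution at its starting rate. This gave dimer shares of 22.7% here and 9.87% in the neighbour. By this reckoning this flask keeps 40.8% of its charge dissolved, which is 50.8% of saturation.

**The forecast.** The forecast gave 35.3% (33.5% to 36.5%) and 48.7% (45% to 52%), reasoning that “partner is consumed almost as soon as it arrives”, and both values lie a little below mine.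

**The result.** This flask gave 35.5% and 49.0%, the yield just under the budget's 36.4%. Gas transfer in this flask had done half of its turnover by 2.50 min, half of the run. The same 14.9 mM spread over the neighbour's 25 mM gives 59.7%, and the neighbour stood a little lower, at 57.4% target, with homo dimer at 11.0%.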